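Locants: cyclohexene ring C1 (O-angelate), C2=C3(CH3), C4 (OAc), C5H2, C6H; side chain C7H(CH3)–C8H2–C9H(OAc)–C10H=C11(CH3)2.
Endgame: the C1 angelate comes from the C1-epimeric alcohol by invertive Mitsunobu esterification, both acetates from a C4,C9-diol, C9–OH from the C9 enone (CBS reduction), and C4–OH from C4H2 by SeO2 allylic oxidation.
Key disconnection C7–C8: one-pot syn-hydroboration of an exocyclic (E)-C6=C7 ethylidene with 9-BBN, then 1,2-metallate transfer of C7 from boron to the brominated carbon C8 of 1-bromo-4-methylpent-3-en-2-one. This creates C6, C7 and the C7–C8 bond and brings in all six remaining carbons.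
Enabling feature: the ring CH (C6) and side-chain CH (C7) form a vicinal pair next to the C1 carbinol, and C8 lies alpha to the C9 oxygen. C6–C7 therefore maps onto an ethylidene whose E geometry is fixed by conjugation to a C1 ketone, the C1 silyloxy group steers the borane, and C8 can be an alpha-bromo ketone carbon.
Rings: the only ring is bought as 3-methylcyclohex-2-enone and no ring is formed. One ring stereocentre (C1, CBS) is set by catalysis and relays to C6, C7 and C4 before it is inverted.

Key step: step 7

Remarks: (R)- and (S)-Me-CBS stand for (3aR)- and (3aS)-1-methyl-3,3-diphenylhexahydropyrrolo[1,2-c][1,3,2]oxazaborole, C18H20BNO. 9-BBN is written as its monomer. It is assumed that the silyloxy group at the doubly allylic C1 of 8 sits pseudoaxial and shields one face of the C6=C7 alkene.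

Step 1
Reactants: 1 3-methylcyclohex-2-en-1-one; 2 acetaldehyde
Product: 4 6-(1-hydroxyethyl)-3-methylcyclohex-2-en-1-one (racemic diastereomer mixture), via lithium dienolate 3 (not isolated)
Conditions: LDA (1.05 equiv), THF, −78 °C; 2, −78 °C; AcOH quench
Reagents that add atoms: none
Why: Kinetic deprotonation by LDA occurs at the alpha-prime carbon C6 and the cross-conjugated dienolate adds to acetaldehyde (directed aldol addition); both new stereocentres are erased in step 2, so their configuration does not matter.

Step 2
Reactants: 4 6-(1-hydroxyethyl)-3-methylcyclohex-2-en-1-one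
Product: 6 (6E)-6-ethylidene-3-methylcyclohex-2-en-1-one, via mesylate 5 (not isolated)
Conditions: MsCl, Et3N, CH2Cl2, 0 °C; then DBU, 0 °C to rt
Reagents that add atoms: methanesulfonyl chloride, CS(=O)(=O)Cl (its atoms are present only in 5)
Why: Mesylation and E1cB elimination complete the aldol condensation and should give the thermodynamically preferred E alkene (methyl turned away from the C1 carbonyl), while the mild base and low temperature avoid drift of the cross-conjugated dienone to the isomeric phenol.

Step 3
Reactants: 6 (6E)-6-ethylidene-3-methylcyclohex-2-en-1-one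
Product: 7 (1S,6E)-6-ethylidene-3-methylcyclohex-2-en-1-ol
Conditions: (R)-Me-CBS (0.15 equiv), catecholborane (1.5 equiv), toluene, −78 °C; aqueous work-up
Reagents that add atoms: none
Why: In this Corey–Bakshi–Shibata reduction the catalyst binds the carbonyl oxygen on the side of the small C2–H flank and away from the large flank (fully substituted C6 with its s-cis ethylidene), so the (R)-catalyst should deliver hydride 1,2 to give the (1S)-alcohol, the only ring stereocentre taken from an external chiral source.

Step 4
Reactants: 7 (1S,6E)-6-ethylidene-3-methylcyclohex-2-en-1-ol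
Product: 8 tert-butyl{[(1S,6E)-6-ethylidene-3-methylcyclohex-2-en-1-yl]oxy}dimethylsilane
Conditions: TBSCl, imidazole, DMF, rt
Reagents that add atoms: tert-butyldimethylsilyl chloride, CC(C)(C)[Si](C)(C)Cl
Why: Imidazole-promoted silylation under non-acidic conditions protects the ionisation-prone doubly allylic alcohol and installs the bulky group that steers steps 7 and 8; no stereocentre is touched.

Step 5
Reactants: 9 4-methylpent-3-en-2-one (mesityl oxide)
Product: 11 trimethyl[(4-methylpenta-1,3-dien-2-yl)oxy]silane, via lithium dienolate 10 (not isolated)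
Conditions: LDA, THF, −78 °C; TMSCl, −78 °C to rt
Reagents that add atoms: chlorotrimethylsilane, C[Si](C)(C)Cl
Why: LDA removes the kinetically most accessible acetyl proton and O-silylation traps the cross-conjugated dienolate (kinetic silyl enol ether formation).

Step 6
Reactants: 11 trimethyl[(4-methylpenta-1,3-dien-2-yl)oxy]silane
Product: 12 1-bromo-4-methylpent-3-en-2-one
Conditions: NBS (1.0 equiv), THF, −78 to 0 °C; aqueous work-up; used fresh
Reagents that add atoms: N-bromosuccinimide, O=C1CCC(=O)N1Br
Why: Electrophilic bromination of a silyl enol ether occurs at its terminal CH2 carbon, so bromine is placed regiospecifically at the alpha-prime carbon and the gamma-methyl groups stay untouched.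

Step 7
Reactants: 8 tert-butyl{[(1S,6E)-6-ethylidene-3-methylcyclohex-2-en-1-yl]oxy}dimethylsilane; 13 9-borabicyclo[3.3.1]nonane (9-BBN); 12 1-bromo-4-methylpent-3-en-2-one
Product: 17 (6R)-6-[(1S,2R)-2-{[tert-butyl(dimethyl)silyl]oxy}-4-methylcyclohex-3-en-1-yl]-2-methylhept-2-en-4-one, via B-alkyl-9-BBN 14 (not isolated), via bromo borate 15 (not isolated), via boron dienolate 16 (not isolated)
Conditions: 13 (1.05 equiv), THF, 65 °C; cool to 0 °C; 12 (1.0 equiv), then KO(2,6-tBu2C6H3) (1.0 equiv) in THF dropwise, 0 °C to rt; aqueous work-up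
Reagents that add atoms: none
Why: 9-BBN adds H to C6 and B to C7 in a concerted four-centre syn addition (14); the hindered phenoxide then deprotonates 12 at its CH2Br carbon, the bromo enolate binds to boron through carbon (15), C7 migrates from boron to C8 with loss of bromide and retention at C7, and the alpha-boryl ketone relaxes to boron dienolate 16, which the liberated phenol protonates to 17. The closest known reaction type is the base-induced alpha-alkylation of alpha-bromo ketones, esters and nitriles with B-alkyl-9-BBN reagents (a 1,2-metallate rearrangement), established for secondary alkyl groups made by hydroboration of exocyclic ethylidene carbocycles; it reverses polarity, because C7, an acceptor carbon in the natural C1/C9 1,5-dioxygen pattern, reacts as the nucleophile and C8 as the electrophilic terminus. No ring is closed. C6 and C7 are created together: their relative configuration follows from syn addition to the E alkene plus retentive migration, and their absolute configuration from attack on the face opposite to the C1 silyloxy group, which is held pseudoaxial by strain with H2 and H7 in the in-plane orientation and by overlap of its C–O bond with both flanking pi systems. The step needs chemoselectivity for C6=C7 over the ring C2=C3 alkene (1-methylcyclohexene-type alkenes are among the slowest substrates for 9-BBN), boron placement at the less substituted C7, migration of the side-chain alkyl rather than a bicyclic B–C bond (the normal course for B-alkyl-9-BBN in this reaction), and an enone in 12 that is inert to the borane, which its beta,beta-disubstitution secures.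

Step 8
Reactants: 17 (6R)-6-[(1S,2R)-2-{[tert-butyl(dimethyl)silyl]oxy}-4-methylcyclohex-3-en-1-yl]-2-methylhept-2-en-4-one
Product: 18 (6R)-6-[(1S,2R,5R)-2-{[tert-butyl(dimethyl)silyl]oxy}-5-hydroxy-4-methylcyclohex-3-en-1-yl]-2-methylhept-2-en-4-one
Conditions: SeO2 (0.3 equiv), tBuOOH (5.5 M in decane, 2.5 equiv), CH2Cl2, 0 °C to rt
Reagents that add atoms: tert-butyl hydroperoxide, CC(C)(C)OO (stoichiometric oxygen source); selenium dioxide, O=[Se]=O (catalytic oxygen carrier)
Why: SeO2 allylic oxidation (ene reaction, then [2,3]-sigmatropic shift) should attack the only electron-rich alkene C2=C3, functionalise the ring CH2 at its more substituted terminus (C4), and deliver oxygen suprafacially on the face opposite to the C1 silyloxy group and the C6 side chain, which sets C4 as R, while the side-chain alkene is shielded by conjugation to the C9 ketone.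

Step 9
Reactants: 18 (6R)-6-[(1S,2R,5R)-2-{[tert-butyl(dimethyl)silyl]oxy}-5-hydroxy-4-methylcyclohex-3-en-1-yl]-2-methylhept-2-en-4-one
Product: 19 (4R,6R)-6-[(1S,2R,5R)-2-{[tert-butyl(dimethyl)silyl]oxy}-5-hydroxy-4-methylcyclohex-3-en-1-yl]-2-methylhept-2-en-4-ol
Conditions: (S)-Me-CBS (0.2 equiv), catecholborane (3 equiv), toluene, −78 °C; aqueous work-up
Reagents that add atoms: none
Why: In this Corey–Bakshi–Shibata reduction of an acyclic enone the alkenyl flank acts as the large group and the CH2 flank as the small one, so the (S)-catalyst should give the (R)-allylic alcohol at C9 by 1,2-reduction under catalyst control, and the free C4 hydroxyl only consumes one equivalent of borane.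

Step 10
Reactants: 19 (4R,6R)-6-[(1S,2R,5R)-2-{[tert-butyl(dimethyl)silyl]oxy}-5-hydroxy-4-methylcyclohex-3-en-1-yl]-2-methylhept-2-en-4-ol
Product: 20 (4R,6R)-6-[(1S,2R,5R)-5-acetoxy-2-{[tert-butyl(dimethyl)silyl]oxy}-4-methylcyclohex-3-en-1-yl]-2-methylhept-2-en-4-yl acetate
Conditions: Ac2O (4 equiv), DMAP (cat.), pyridine (solvent), 0 °C to rt
Reagents that add atoms: acetic anhydride, CC(=O)OC(C)=O
Why: DMAP-catalysed acylation esterifies both secondary allylic alcohols in one operation while C1 stays masked as its silyl ether, which differentiates the three oxygens without touching a stereocentre.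

Step 11
Reactants: 20 (4R,6R)-6-[(1S,2R,5R)-5-acetoxy-2-{[tert-butyl(dimethyl)silyl]oxy}-4-methylcyclohex-3-en-1-yl]-2-methylhept-2-en-4-yl acetate
Product: 21 (4R,6R)-6-[(1S,2R,5R)-5-acetoxy-2-hydroxy-4-methylcyclohex-3-en-1-yl]-2-methylhept-2-en-4-yl acetate
Conditions: TBAF (1.5 equiv), AcOH (1.5 equiv), THF, 0 °C to rt
Reagents that add atoms: none
Why: Fluoride cleaves the Si–O bond selectively, and the acetic acid buffer keeps the medium too weakly basic for acetate cleavage or migration.

Step 12
Reactants: 21 (4R,6R)-6-[(1S,2R,5R)-5-acetoxy-2-hydroxy-4-methylcyclohex-3-en-1-yl]-2-methylhept-2-en-4-yl acetate; 22 (2Z)-2-methylbut-2-enoic acid (angelic acid)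
Product: 23 (1S,4R,6S)-4-acetoxy-6-[(2R,4R)-4-acetoxy-6-methylhept-5-en-2-yl]-3-methylcyclohex-2-en-1-yl (2Z)-2-methylbut-2-enoate (target)
Conditions: 22 (2 equiv), PPh3 (2 equiv), DIAD (2 equiv), toluene, 0 °C to rt
Reagents that add atoms: none
Why: In this Mitsunobu reaction the pseudoaxial allylic C1 hydroxyl is activated and displaced by angelate in an SN2 process from the face opposite to the C6 side chain, which inverts C1 to S (cis to the C4 acetate, trans to the side chain); the acid reacts as a carboxylate and is never activated at its carbonyl, so the Z alkene should not isomerise, and the SN2′ position C3 is fully substituted.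

Compound list
1 | 3-methylcyclohex-2-en-1-one | CC1=CC(=O)CCC1 | starting material
2 | acetaldehyde | CC=O | starting material
3 | lithium 4-methylcyclohexa-1,3-dien-2-olate | [Li+].[O-]C1=CCCC(C)=C1 | intermediate
4 | 6-(1-hydroxyethyl)-3-methylcyclohex-2-en-1-one (racemic diastereomer mixture) | CC(O)C1CCC(C)=CC1=O | intermediate
5 | 1-(4-methyl-2-oxocyclohex-3-en-1-yl)ethyl methanesulfonate | CC(OS(C)(=O)=O)C1CCC(C)=CC1=O | intermediate
6 | (6E)-6-ethylidene-3-methylcyclohex-2-en-1-one | O=C1C=C(C)CC/C1=C\C | intermediate
7 | (1S,6E)-6-ethylidene-3-methylcyclohex-2-en-1-ol | O[C@H]1C=C(C)CC/C1=C\C | intermediate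
8 | tert-butyl{[(1S,6E)-6-ethylidene-3-methylcyclohex-2-en-1-yl]oxy}dimethylsilane | CC(C)(C)[Si](C)(C)O[C@H]1C=C(C)CC/C1=C\C | intermediate
9 | 4-methylpent-3-en-2-one (mesityl oxide) | CC(=O)C=C(C)C | starting material
10 | lithium 4-methylpenta-1,3-dien-2-olate | [Li+].[O-]C(=C)C=C(C)C | intermediate
11 | trimethyl[(4-methylpenta-1,3-dien-2-yl)oxy]silane | C=C(O[Si](C)(C)C)C=C(C)C | intermediate
12 | 1-bromo-4-methylpent-3-en-2-one | BrCC(=O)C=C(C)C | intermediate
13 | 9-borabicyclo[3.3.1]nonane (9-BBN, monomer) | B1C2CCCC1CCC2 | starting material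
14 | 9-{(1S)-1-[(1S,2R)-2-{[tert-butyl(dimethyl)silyl]oxy}-4-methylcyclohex-3-en-1-yl]ethyl}-9-borabicyclo[3.3.1]nonane (side chain cis to the silyloxy group) | CC(C)(C)[Si](C)(C)O[C@H]1C=C(C)CC[C@H]1[C@H](C)B2C3CCCC2CCC3 | intermediate
15 | potassium borate from 14 and the C-bound bromo enolate of 12 (ring and C7 configuration as in 14, CHBr centre unassigned) | [K+].CC(C)(C)[Si](C)(C)O[C@H]1C=C(C)CC[C@H]1[C@H](C)[B-]2(C(Br)C(=O)C=C(C)C)C3CCCC2CCC3 | intermediate
16 | O-(9-borabicyclo[3.3.1]nonan-9-yl) dienolate of 17 (enolate geometry unassigned) | CC(C)(C)[Si](C)(C)O[C@H]1C=C(C)CC[C@H]1[C@H](C)C=C(OB2C3CCCC2CCC3)C=C(C)C | intermediate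
17 | (6R)-6-[(1S,2R)-2-{[tert-butyl(dimethyl)silyl]oxy}-4-methylcyclohex-3-en-1-yl]-2-methylhept-2-en-4-one | CC(C)(C)[Si](C)(C)O[C@H]1C=C(C)CC[C@H]1[C@H](C)CC(=O)C=C(C)C | intermediate
18 | (6R)-6-[(1S,2R,5R)-2-{[tert-butyl(dimethyl)silyl]oxy}-5-hydroxy-4-methylcyclohex-3-en-1-yl]-2-methylhept-2-en-4-one | CC(C)(C)[Si](C)(C)O[C@H]1C=C(C)[C@H](O)C[C@H]1[C@H](C)CC(=O)C=C(C)C | intermediate
19 | (4R,6R)-6-[(1S,2R,5R)-2-{[tert-butyl(dimethyl)silyl]oxy}-5-hydroxy-4-methylcyclohex-3-en-1-yl]-2-methylhept-2-en-4-ol | CC(C)(C)[Si](C)(C)O[C@H]1C=C(C)[C@H](O)C[C@H]1[C@H](C)C[C@H](C=C(C)C)O | intermediate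
20 | (4R,6R)-6-[(1S,2R,5R)-5-acetoxy-2-{[tert-butyl(dimethyl)silyl]oxy}-4-methylcyclohex-3-en-1-yl]-2-methylhept-2-en-4-yl acetate | CC(C)(C)[Si](C)(C)O[C@H]1C=C(C)[C@H](OC(C)=O)C[C@H]1[C@H](C)C[C@H](C=C(C)C)OC(C)=O | intermediate
21 | (4R,6R)-6-[(1S,2R,5R)-5-acetoxy-2-hydroxy-4-methylcyclohex-3-en-1-yl]-2-methylhept-2-en-4-yl acetate | O[C@H]1C=C(C)[C@H](OC(C)=O)C[C@H]1[C@H](C)C[C@H](C=C(C)C)OC(C)=O | intermediate
22 | (2Z)-2-methylbut-2-enoic acid (angelic acid) | C/C=C(/C)C(=O)O | starting material
23 | (1S,4R,6S)-4-acetoxy-6-[(2R,4R)-4-acetoxy-6-methylhept-5-en-2-yl]-3-methylcyclohex-2-en-1-yl (2Z)-2-methylbut-2-enoate | C/C=C(/C)C(=O)O[C@@H]1C=C(C)[C@H](OC(C)=O)C[C@H]1[C@H](C)C[C@H](C=C(C)C)OC(C)=O | target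

Total step count: 12. Longest linear sequence: 10 steps (steps 1–4 and 7–12, from 1).

Steps most likely to fail

Step 7. Capture of the bromo enolate by the hindered secondary borane may be slower than base-induced self-condensation or gamma-deprotonation of the bromo enone, so that the transfer stalls. Partial hydroboration on the silyloxy face would also erode the C6/C7 control. The fallback sets out from 14 (made from 8 and 13 as before). The boron-to-carbon transfer is run with ethyl bromoacetate and the same phenoxide, the most robust partner of this reaction type, to give the ester F1. This is converted with MeNH(OMe)·HCl and iPrMgCl into the Weinreb amide F2. Addition of 2-methylprop-1-enylmagnesium bromide then builds the enone stepwise and rejoins the route at 17.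

Step 8. The ring alkene is deactivated by the allylic silyloxy group, so the oxidation may be sluggish. It may lose site selectivity toward the C3 methyl group or the carbon alpha to the ketone, or run on to the ketone level. The fallback sets out from 17. Allylic oxidation is taken deliberately to the ketone level with CrO3·3,5-dimethylpyrazole (CH2Cl2, −20 °C) to give the diketone F3, which makes the facial course of the C–H oxidation irrelevant. Both ketones are then reduced in one operation with (S)-Me-CBS and catecholborane. 2-Methylcyclohex-2-enones are a privileged substrate class for this catalyst. The same catalyst enantiomer that gives R at C9 should give R at C4 (C3 as the large flank, C5 as the small one), provided catalyst control overrides the substrate's preference for axial hydride delivery. The route is rejoined at 19.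

Step 12. The activated pseudoaxial C1 oxygen is antiperiplanar to the axial C6–H. Elimination to a conjugated ring diene, or ionisation to an allyl cation with loss of stereochemical integrity, may therefore outrun substitution by the weakly acidic angelic acid. The fallback sets out from 21. Dess–Martin oxidation (NaHCO3, CH2Cl2) gives the enone F4. Luche reduction (NaBH4, CeCl3·7H2O, MeOH, −78 °C) by axial hydride delivery should give the equatorial alcohol F5, trans to the side chain and cis to the C4 acetate. Yamaguchi esterification with the mixed anhydride F6 (from 22, 2,4,6-trichlorobenzoyl chloride and Et3N, then DMAP in toluene at the lowest workable temperature to limit Z-to-E isomerisation) rejoins the route at 23.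

Further compounds
F1 | step 7 | ethyl (3R)-3-[(1S,2R)-2-{[tert-butyl(dimethyl)silyl]oxy}-4-methylcyclohex-3-en-1-yl]butanoate | CC(C)(C)[Si](C)(C)O[C@H]1C=C(C)CC[C@H]1[C@H](C)CC(=O)OCC
F2 | step 7 | (3R)-3-[(1S,2R)-2-{[tert-butyl(dimethyl)silyl]oxy}-4-methylcyclohex-3-en-1-yl]-N-methoxy-N-methylbutanamide | CC(C)(C)[Si](C)(C)O[C@H]1C=C(C)CC[C@H]1[C@H](C)CC(=O)N(C)OC
F3 | step 8 | (6R)-6-[(1S,2R)-2-{[tert-butyl(dimethyl)silyl]oxy}-4-methyl-5-oxocyclohex-3-en-1-yl]-2-methylhept-2-en-4-one | CC(C)(C)[Si](C)(C)O[C@H]1C=C(C)C(=O)C[C@H]1[C@H](C)CC(=O)C=C(C)C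
F4 | step 12 | (4R,6R)-6-[(1S,5R)-5-acetoxy-4-methyl-2-oxocyclohex-3-en-1-yl]-2-methylhept-2-en-4-yl acetate | O=C1C=C(C)[C@H](OC(C)=O)C[C@H]1[C@H](C)C[C@H](C=C(C)C)OC(C)=O
F5 | step 12 | (4R,6R)-6-[(1S,2S,5R)-5-acetoxy-2-hydroxy-4-methylcyclohex-3-en-1-yl]-2-methylhept-2-en-4-yl acetate | O[C@@H]1C=C(C)[C@H](OC(C)=O)C[C@H]1[C@H](C)C[C@H](C=C(C)C)OC(C)=O
F6 | step 12 | (2Z)-2-methylbut-2-enoic 2,4,6-trichlorobenzoic anhydride | C/C=C(/C)C(=O)OC(=O)c1c(Cl)cc(Cl)cc1Cl
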